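**Retrosynthetic overview**
- The target is a 3-methyl-2,5-dihydro-1-benzoxepine fused to ring A of a dihydrochalcone. The last step only removes four MOM groups.
- Key disconnection: the oxepine ring is cut at aryl C9a–O1 and aryl C5a–C5. This gives an aryne (C5a≡C9a) of the MOM-protected dihydrochalcone and 2-methyl-2-vinyloxirane, joined by a formal [5+2] σ-insertion with allylic transposition.
- Enabling feature: C5a and C9a are adjacent on ring A, and C5a is flanked by the C6 oxygen. In the aryne this oxygen steers the oxirane oxygen to C9a and the carbanion to C5a. The unit O1–C2–C3(Me)=C4–C5 is the ring-opened, transposed skeleton of the vinyl oxirane.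
- Aryne precursor: an ortho-silylaryl triflate built on phloroglucinol. SiMe3 comes from ortho-bromination and retro-Brook shift; the acyl chain comes from directed ortho-metalation between two OMOM groups and a Weinreb amide. Ring A is symmetric until the silyl group is placed, so only one aryne can form.
- Ring order: rings A and B are bought (phloroglucinol, methyl dihydrocaffeate). The oxepine is the only ring formed, in the key step.

Key step: step 9

Remark: 2-methyl-2-vinyloxirane is used as the commercial racemate. Its stereocentre becomes sp2 in step 9, the target is achiral, and the alkene inside the seven-membered ring can only be Z.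

**Route**

Step 1
Reactants: 1 methyl 3-(3,4-dihydroxyphenyl)propanoate
Product: 2 methyl 3-[3,4-bis(methoxymethoxy)phenyl]propanoate
Conditions: MOMCl, i-Pr2NEt, CH2Cl2, 0 °C → rt
Reagents that add atoms: chloromethyl methyl ether, COCCl
Why: Williamson-type O-alkylation of both catechol hydroxyls by the reactive α-chloro ether under amine base should give the bis-MOM acetal and leave the methyl ester untouched.

Step 2
Reactants: 2 methyl 3-[3,4-bis(methoxymethoxy)phenyl]propanoate
Product: 3 3-[3,4-bis(methoxymethoxy)phenyl]-N-methoxy-N-methylpropanamide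
Conditions: MeNH(OMe)·HCl, i-PrMgCl, THF, –20 °C → 0 °C
Reagents that add atoms: N,O-dimethylhydroxylamine hydrochloride, CNOC.Cl
Why: Aminolysis of the ester by the chloromagnesium amide (Weinreb amide synthesis from esters) should stop at the amide because the chelated tetrahedral adduct does not take up a second nucleophile, and MOM acetals tolerate the base.

Step 3
Reactants: 4 phloroglucinol
Product: 5 3,5-bis(methoxymethoxy)phenol
Conditions: MOMCl (2 equiv), i-Pr2NEt, DMF, 0 °C → rt
Reagents that add atoms: chloromethyl methyl ether, COCCl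
Why: Statistical Williamson O-alkylation of the threefold symmetric triol with two equivalents of MOMCl should give the bis-ether as the main separable fraction, keeping one phenol as the later C–O leaving-group site.

Step 4
Reactants: 5 3,5-bis(methoxymethoxy)phenol
Product: 6 2-bromo-3,5-bis(methoxymethoxy)phenol
Conditions: NBS (1.0 equiv), i-Pr2NH (cat.), CH2Cl2, –78 °C → 0 °C
Reagents that add atoms: N-bromosuccinimide, O=C1CCC(=O)N1Br
Why: Electrophilic aromatic bromination under the amine-mediated NBS protocol, which delivers bromine ortho to the phenolic hydroxyl (the two ortho positions are equivalent), should give the ortho-bromophenol at low temperature.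

Step 5
Reactants: 6 2-bromo-3,5-bis(methoxymethoxy)phenol
Product: 10 triisopropyl[3,5-bis(methoxymethoxy)-2-(trimethylsilyl)phenoxy]silane, via aryl trimethylsilyl ether 7 (not isolated), via ortho-lithiated aryl silyl ether 8 (not isolated), via lithium 2-silylphenoxide 9 (not isolated)
Conditions: HMDS, THF, 65 °C, evaporate; n-BuLi, THF, –78 °C → 0 °C; TIPSOTf, –78 °C → rt
Reagents that add atoms: hexamethyldisilazane, C[Si](C)(C)N[Si](C)(C)C; triisopropylsilyl trifluoromethanesulfonate, CC(C)[Si](OS(=O)(=O)C(F)(F)F)(C(C)C)C(C)C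
Why: O-silylation followed by bromine–lithium exchange should trigger the 1,3 O→C silyl shift (retro-Brook rearrangement) that puts SiMe3 on the ring, and the resulting lithium phenoxide, the species normally triflated at this point, is capped with TIPSOTf as a bulky, non-directing silyl ether.

Step 6
Reactants: 10 triisopropyl[3,5-bis(methoxymethoxy)-2-(trimethylsilyl)phenoxy]silane; 3 3-[3,4-bis(methoxymethoxy)phenyl]-N-methoxy-N-methylpropanamide
Product: 13 3-[3,4-bis(methoxymethoxy)phenyl]-1-[2,6-bis(methoxymethoxy)-4-(triisopropylsilyloxy)-3-(trimethylsilyl)phenyl]propan-1-one, via aryllithium 11 (not isolated), via lithium hemiaminal alkoxide 12 (not isolated)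
Conditions: n-BuLi, THF, 0 °C; then 3, –78 °C → 0 °C; aq NH4Cl
Reagents that add atoms: none
Why: Directed ortho-metalation should remove the only ring hydrogen flanked by two coordinating OMOM groups (the OTIPS group is too bulky to direct), and the aryllithium is acylated by the Weinreb amide through a chelated tetrahedral adduct that releases the ketone only on work-up.

Step 7
Reactants: 13 3-[3,4-bis(methoxymethoxy)phenyl]-1-[2,6-bis(methoxymethoxy)-4-(triisopropylsilyloxy)-3-(trimethylsilyl)phenyl]propan-1-one
Product: 14 3-[3,4-bis(methoxymethoxy)phenyl]-1-[4-hydroxy-2,6-bis(methoxymethoxy)-3-(trimethylsilyl)phenyl]propan-1-one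
Conditions: TBAF, AcOH, THF, 0 °C
Reagents that add atoms: none
Why: Fluoride-mediated desilylation should cleave the aryl O–Si bond (the phenoxide para to the ketone is a good leaving group), while the ring C–SiMe3 bond, the MOM acetals and the ketone are inert to buffered TBAF at 0 °C.

Step 8
Reactants: 14 3-[3,4-bis(methoxymethoxy)phenyl]-1-[4-hydroxy-2,6-bis(methoxymethoxy)-3-(trimethylsilyl)phenyl]propan-1-one
Product: 15 4-{3-[3,4-bis(methoxymethoxy)phenyl]propanoyl}-3,5-bis(methoxymethoxy)-2-(trimethylsilyl)phenyl trifluoromethanesulfonate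
Conditions: Tf2O, pyridine, CH2Cl2, 0 °C
Reagents that add atoms: trifluoromethanesulfonic anhydride, O=S(=O)(OS(=O)(=O)C(F)(F)F)C(F)(F)F
Why: O-sulfonylation of the only free hydroxyl with triflic anhydride and pyridine should give the ortho-silylaryl triflate aryne precursor, since nothing else in the molecule is nucleophilic enough to react.

Step 9
Reactants: 15 4-{3-[3,4-bis(methoxymethoxy)phenyl]propanoyl}-3,5-bis(methoxymethoxy)-2-(trimethylsilyl)phenyl trifluoromethanesulfonate; 16 2-methyl-2-vinyloxirane (racemic)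
Product: 19 3-[3,4-bis(methoxymethoxy)phenyl]-1-[6,8-bis(methoxymethoxy)-3-methyl-2,5-dihydro-1-benzoxepin-7-yl]propan-1-one, via aryne 17 (not isolated), via oxiranium aryl anion zwitterion 18 (not isolated)
Conditions: CsF, 16 (excess), MeCN, 25 °C
Reagents that add atoms: none
Why: Proposed new method: fluoride removes SiMe3 from 15 and triflate leaves to give aryne 17; the oxirane oxygen of 16 adds to the aryne carbon remote from the flanking OMOM group, and the aryl anion/O-aryl oxiranium zwitterion 18 should collapse by intramolecular SN2′ attack of the carbanion on the vinyl terminus with cleavage of the quaternary C–O bond. The closest known reaction types are the aryne σ-insertion into the C–O bond of epoxides that gives 2,3-dihydrobenzofurans and the aryne-triggered aza-Claisen ring expansion of 2-vinylazetidines to benzazocines; the vinylogous SN2′ mode with an oxirane is the new element. The seven-membered ring closes through a six-membered cyclic transition state (equivalent to a charge-accelerated [3,3] shift), a formal [5+2] annulation in which the three oxirane atoms, the two vinyl carbons and the two aryne carbons become the ring, driven by release of aryne and oxirane strain. No stereocentre is formed, the quaternary centre of 16 becomes sp2, and the ring alkene can only be Z. The step needs C–O formation at the aryne carbon remote from the flanking OMOM group, which that inductively withdrawing group secures by distorting the aryne so that the carbanion develops next to it. It also needs SN2′ closure instead of direct collapse to a 3-methyl-3-vinyl-2,3-dihydrobenzofuran, favoured by the six- over four-membered transition state and the fully substituted oxirane carbon; an ene pathway is excluded because the allylic carbon of 16 bears no hydrogen.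

Step 10
Reactants: 19 3-[3,4-bis(methoxymethoxy)phenyl]-1-[6,8-bis(methoxymethoxy)-3-methyl-2,5-dihydro-1-benzoxepin-7-yl]propan-1-one
Product: 20 3-(3,4-dihydroxyphenyl)-1-(6,8-dihydroxy-3-methyl-2,5-dihydro-1-benzoxepin-7-yl)propan-1-one
Conditions: 3 M aq HCl, MeOH, 40 °C
Reagents that add atoms: none
Why: Acid-catalysed transacetalisation of the four MOM ethers in methanol (the two ortho to the ketone are activated by hydrogen bonding) should free the phenols under conditions mild enough for the trisubstituted ring alkene and the allyl aryl ether, giving the achiral target.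

**Compound list**
1 | methyl 3-(3,4-dihydroxyphenyl)propanoate | COC(=O)CCc1ccc(O)c(O)c1 | starting material
2 | methyl 3-[3,4-bis(methoxymethoxy)phenyl]propanoate | COC(=O)CCc1ccc(OCOC)c(OCOC)c1 | intermediate
3 | 3-[3,4-bis(methoxymethoxy)phenyl]-N-methoxy-N-methylpropanamide | CON(C)C(=O)CCc1ccc(OCOC)c(OCOC)c1 | intermediate
4 | phloroglucinol (benzene-1,3,5-triol) | Oc1cc(O)cc(O)c1 | starting material
5 | 3,5-bis(methoxymethoxy)phenol | COCOc1cc(O)cc(OCOC)c1 | intermediate
6 | 2-bromo-3,5-bis(methoxymethoxy)phenol | COCOc1cc(O)c(Br)c(OCOC)c1 | intermediate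
7 | [2-bromo-3,5-bis(methoxymethoxy)phenoxy]trimethylsilane | COCOc1cc(O[Si](C)(C)C)c(Br)c(OCOC)c1 | intermediate
8 | [2-lithio-3,5-bis(methoxymethoxy)phenoxy]trimethylsilane | COCOc1cc(O[Si](C)(C)C)c([Li])c(OCOC)c1 | intermediate
9 | lithium 3,5-bis(methoxymethoxy)-2-(trimethylsilyl)phenolate | COCOc1cc([O-])c([Si](C)(C)C)c(OCOC)c1.[Li+] | intermediate
10 | triisopropyl[3,5-bis(methoxymethoxy)-2-(trimethylsilyl)phenoxy]silane | COCOc1cc(O[Si](C(C)C)(C(C)C)C(C)C)c([Si](C)(C)C)c(OCOC)c1 | intermediate
11 | [2,6-bis(methoxymethoxy)-4-(triisopropylsilyloxy)-3-(trimethylsilyl)phenyl]lithium | COCOc1cc(O[Si](C(C)C)(C(C)C)C(C)C)c([Si](C)(C)C)c(OCOC)c1[Li] | intermediate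
12 | lithium 3-[3,4-bis(methoxymethoxy)phenyl]-1-[2,6-bis(methoxymethoxy)-4-(triisopropylsilyloxy)-3-(trimethylsilyl)phenyl]-1-[methoxy(methyl)amino]propan-1-olate (racemic) | COCOc1cc(O[Si](C(C)C)(C(C)C)C(C)C)c([Si](C)(C)C)c(OCOC)c1C([O-])(CCc2ccc(OCOC)c(OCOC)c2)N(C)OC.[Li+] | intermediate
13 | 3-[3,4-bis(methoxymethoxy)phenyl]-1-[2,6-bis(methoxymethoxy)-4-(triisopropylsilyloxy)-3-(trimethylsilyl)phenyl]propan-1-one | COCOc1cc(O[Si](C(C)C)(C(C)C)C(C)C)c([Si](C)(C)C)c(OCOC)c1C(=O)CCc2ccc(OCOC)c(OCOC)c2 | intermediate
14 | 3-[3,4-bis(methoxymethoxy)phenyl]-1-[4-hydroxy-2,6-bis(methoxymethoxy)-3-(trimethylsilyl)phenyl]propan-1-one | COCOc1cc(O)c([Si](C)(C)C)c(OCOC)c1C(=O)CCc2ccc(OCOC)c(OCOC)c2 | intermediate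
15 | 4-{3-[3,4-bis(methoxymethoxy)phenyl]propanoyl}-3,5-bis(methoxymethoxy)-2-(trimethylsilyl)phenyl trifluoromethanesulfonate | COCOc1cc(OS(=O)(=O)C(F)(F)F)c([Si](C)(C)C)c(OCOC)c1C(=O)CCc2ccc(OCOC)c(OCOC)c2 | intermediate
16 | 2-methyl-2-vinyloxirane (racemic) | C=CC1(C)CO1 | starting material
17 | 3-[3,4-bis(methoxymethoxy)phenyl]-1-[3,4-didehydro-2,6-bis(methoxymethoxy)phenyl]propan-1-one (aryne) | COCOC1=CC#CC(OCOC)=C1C(=O)CCc2ccc(OCOC)c(OCOC)c2 | intermediate
18 | 1-aryl-2-ethenyl-2-methyloxiran-1-ium zwitterion with the carbanion on the ring carbon next to the oxonium-bearing carbon | COCOC1=CC([O+]2CC2(C)C=C)=[C-]C(OCOC)=C1C(=O)CCc3ccc(OCOC)c(OCOC)c3 | intermediate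
19 | 3-[3,4-bis(methoxymethoxy)phenyl]-1-[6,8-bis(methoxymethoxy)-3-methyl-2,5-dihydro-1-benzoxepin-7-yl]propan-1-one | CC1=CCc2c(cc(OCOC)c(C(=O)CCc3ccc(OCOC)c(OCOC)c3)c2OCOC)OC1 | intermediate
20 | 3-(3,4-dihydroxyphenyl)-1-(6,8-dihydroxy-3-methyl-2,5-dihydro-1-benzoxepin-7-yl)propan-1-one | CC1=CCc2c(cc(O)c(C(=O)CCc3ccc(O)c(O)c3)c2O)OC1 | target

**Step count and risks**

Total steps: 10. Longest linear sequence: 8 steps (steps 3 to 10, from phloroglucinol).

Steps most likely to fail:

1. Step 9 (proposed new method). The zwitterion may collapse directly at the oxiranium carbon (five-membered ring), or the aryl anion may be protonated by acetonitrile before the SN2′ closure, or the weakly nucleophilic oxirane may lose the aryne to fluoride or solvent. The fallback uses known chemistry, sets out from 5 and comes back at 19. Phenol 5 is silylated with TIPSCl and imidazole to triisopropyl[3,5-bis(methoxymethoxy)phenoxy]silane F1. Directed ortho-lithiation between the two OMOM groups (n-BuLi) and acylation with 3 gives 3-[3,4-bis(methoxymethoxy)phenyl]-1-[2,6-bis(methoxymethoxy)-4-(triisopropylsilyloxy)phenyl]propan-1-one F2. Buffered TBAF frees 3-[3,4-bis(methoxymethoxy)phenyl]-1-[4-hydroxy-2,6-bis(methoxymethoxy)phenyl]propan-1-one F3. O-allylation (allyl bromide, K2CO3, acetone) gives 1-[4-(allyloxy)-2,6-bis(methoxymethoxy)phenyl]-3-[3,4-bis(methoxymethoxy)phenyl]propan-1-one F4. Aromatic Claisen rearrangement (N,N-diethylaniline, 190 °C; both ortho positions are equivalent and the para position is blocked) gives 1-[3-allyl-4-hydroxy-2,6-bis(methoxymethoxy)phenyl]-3-[3,4-bis(methoxymethoxy)phenyl]propan-1-one F5. O-alkylation with 3-chloro-2-methylprop-1-ene (K2CO3, NaI cat., DMF) gives 1-[3-allyl-2,6-bis(methoxymethoxy)-4-(2-methylallyloxy)phenyl]-3-[3,4-bis(methoxymethoxy)phenyl]propan-1-one F6. Ring-closing metathesis with second-generation Grubbs catalyst (CH2Cl2, 40 °C) then closes the dihydrooxepine to 19.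

2. Step 6. The hindered aryllithium may take a proton from the α-methylene of the Weinreb amide instead of adding, so that acyl transfer stalls and 10 is returned. The fallback sets out from 10 (with ester 2 as the side-chain source) and comes back at 13. Ester 2 is reduced with i-Bu2AlH at –78 °C to 3-[3,4-bis(methoxymethoxy)phenyl]propanal F7. The aryllithium from 10 adds to this far more electrophilic aldehyde at –78 °C to give racemic 3-[3,4-bis(methoxymethoxy)phenyl]-1-[2,6-bis(methoxymethoxy)-4-(triisopropylsilyloxy)-3-(trimethylsilyl)phenyl]propan-1-ol F8. Dess–Martin oxidation then gives 13.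

3. Step 4. Bromination may occur para to the hydroxyl (between the two OMOM groups), or the very electron-rich ring may be brominated twice. The fallback places the silyl group by carbamate-directed ortho-metalation instead of bromination and retro-Brook shift; it sets out from 5 and comes back at 10. Phenol 5 is carbamoylated (ClC(O)NEt2, K2CO3, MeCN) to 3,5-bis(methoxymethoxy)phenyl N,N-diethylcarbamate F9. Ortho-lithiation between the carbamate and an OMOM group (s-BuLi, TMEDA, THF, –78 °C) with a TMSCl quench gives 3,5-bis(methoxymethoxy)-2-(trimethylsilyl)phenyl N,N-diethylcarbamate F10. Reductive removal of the carbamate (LiAlH4, THF) gives 3,5-bis(methoxymethoxy)-2-(trimethylsilyl)phenol F11. Silylation with TIPSOTf and 2,6-lutidine then gives 10.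

**Further compounds**
F1 | step 9 | triisopropyl[3,5-bis(methoxymethoxy)phenoxy]silane | COCOc1cc(O[Si](C(C)C)(C(C)C)C(C)C)cc(OCOC)c1
F2 | step 9 | 3-[3,4-bis(methoxymethoxy)phenyl]-1-[2,6-bis(methoxymethoxy)-4-(triisopropylsilyloxy)phenyl]propan-1-one | COCOc1cc(O[Si](C(C)C)(C(C)C)C(C)C)cc(OCOC)c1C(=O)CCc2ccc(OCOC)c(OCOC)c2
F3 | step 9 | 3-[3,4-bis(methoxymethoxy)phenyl]-1-[4-hydroxy-2,6-bis(methoxymethoxy)phenyl]propan-1-one | COCOc1cc(O)cc(OCOC)c1C(=O)CCc2ccc(OCOC)c(OCOC)c2
F4 | step 9 | 1-[4-(allyloxy)-2,6-bis(methoxymethoxy)phenyl]-3-[3,4-bis(methoxymethoxy)phenyl]propan-1-one | COCOc1cc(OCC=C)cc(OCOC)c1C(=O)CCc2ccc(OCOC)c(OCOC)c2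
F5 | step 9 | 1-[3-allyl-4-hydroxy-2,6-bis(methoxymethoxy)phenyl]-3-[3,4-bis(methoxymethoxy)phenyl]propan-1-one | COCOc1cc(O)c(CC=C)c(OCOC)c1C(=O)CCc2ccc(OCOC)c(OCOC)c2
F6 | step 9 | 1-[3-allyl-2,6-bis(methoxymethoxy)-4-(2-methylallyloxy)phenyl]-3-[3,4-bis(methoxymethoxy)phenyl]propan-1-one | COCOc1cc(OCC(C)=C)c(CC=C)c(OCOC)c1C(=O)CCc2ccc(OCOC)c(OCOC)c2
F7 | step 6 | 3-[3,4-bis(methoxymethoxy)phenyl]propanal | COCOc1ccc(CCC=O)cc1OCOC
F8 | step 6 | 3-[3,4-bis(methoxymethoxy)phenyl]-1-[2,6-bis(methoxymethoxy)-4-(triisopropylsilyloxy)-3-(trimethylsilyl)phenyl]propan-1-ol (racemic) | COCOc1cc(O[Si](C(C)C)(C(C)C)C(C)C)c([Si](C)(C)C)c(OCOC)c1C(O)CCc2ccc(OCOC)c(OCOC)c2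
F9 | step 4 | 3,5-bis(methoxymethoxy)phenyl N,N-diethylcarbamate | COCOc1cc(OC(=O)N(CC)CC)cc(OCOC)c1
F10 | step 4 | 3,5-bis(methoxymethoxy)-2-(trimethylsilyl)phenyl N,N-diethylcarbamate | COCOc1cc(OC(=O)N(CC)CC)c([Si](C)(C)C)c(OCOC)c1
F11 | step 4 | 3,5-bis(methoxymethoxy)-2-(trimethylsilyl)phenol | COCOc1cc(O)c([Si](C)(C)C)c(OCOC)c1
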